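The route cuts the C3–C3a bond of the indane. In the target, the exocyclic C3=C8 double bond carries its C8 hydrogen cis to the ring-fusion carbon C3a and the dihydrobenzofuran-5-yl group cis to C2. That is the pattern left when an aryl carbon and a hydrogen add to the same side of a C3≡C8 alkyne. A palladium-catalysed reductive alkyne cyclisation therefore closes the five-membered ring and fixes the alkene geometry in one operation, without touching a stereocentre. Its precursor is the acyclic octamethyl ether carrying a 2-bromo-4,6-dimethoxyphenyl group on C1, the propargylic centre C2 and the trans-dihydrobenzofuran, assembled by Sonogashira coupling of two enantiopure halves.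

Key step: step 14

Remark on locants: indane C1 bears the 4-oxygenated phenyl, C2 the 3,5-dioxygenated phenyl, C3 is the ring carbon of the exocyclic alkene, C3a and C7a are the fusion carbons next to C3 and C1, C8 is the exocyclic CH; "benzofuran C2/C3" refer to the dihydrobenzofuran.

Remark on the chemistry: the sense of induction of the chiral rhodium catalysts in steps 3 and 11 is assigned by analogy with simpler substrates; if the first analysis shows the opposite sense, the mirror-image ligand is used and nothing else changes.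

Step 1
Reactants: 1 1-bromo-3,5-dimethoxybenzene
Product: 2 2-bromo-4,6-dimethoxybenzaldehyde
Conditions: POCl3, DMF, 0 to 90 °C; aq NaOAc
Reagents that add atoms: N,N-dimethylformamide CN(C)C=O; water O
Why: Vilsmeier–Haack formylation, in which the chloroiminium electrophile attacks the position para to one methoxy group and ortho to the other (next to bromine) in preference to the more shielded position between the two methoxy groups, the minor regioisomer being removed by crystallisation.

Step 2
Reactants: 2 2-bromo-4,6-dimethoxybenzaldehyde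
Product: 3 methyl (2E)-3-(2-bromo-4,6-dimethoxyphenyl)prop-2-enoate
Conditions: (MeO)2P(O)CH2CO2Me, NaH, THF, 0 °C to rt
Reagents that add atoms: trimethyl phosphonoacetate COC(=O)CP(=O)(OC)OC
Why: Horner–Wadsworth–Emmons olefination, in which the stabilised phosphonate anion adds reversibly and eliminates through the more stable adduct, so the E enoate is expected even from this doubly ortho-substituted aldehyde.

Step 3
Reactants: 3 methyl (2E)-3-(2-bromo-4,6-dimethoxyphenyl)prop-2-enoate; 4 4-methoxyphenylboronic acid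
Product: 5 methyl (3S)-3-(2-bromo-4,6-dimethoxyphenyl)-3-(4-methoxyphenyl)propanoate
Conditions: [RhCl(C2H4)2]2 (2.5 mol%), (R,R)-Ph-bod* [(1R,4R)-2,5-diphenylbicyclo[2.2.2]octa-2,5-diene] (5.5 mol%), KOH (0.5 equiv), dioxane/H2O 10:1, 50 °C
Reagents that add atoms: none
Why: Hayashi–Miyaura conjugate arylation, in which the aryl group passes from boron to monovalent rhodium, inserts across the enoate and is released by protonation, the chiral diene directing it to the Re face of the β-carbon so that C1 is set as S, while the twisted 2,6-disubstituted aryl group behaves like a branched β-substituent (a tolerated class) and its C–Br bond is inert to the catalyst.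

Step 4
Reactants: 6 1-iodo-3,5-dimethoxybenzene; 7 1,3,5-trimethoxybenzene
Product: 10 (3,5-dimethoxyphenyl)(2,4,6-trimethoxyphenyl)iodonium trifluoromethanesulfonate, via hydroxy(tosyloxy)iodoarene 8 (not isolated), via iodonium tosylate 9 (not isolated)
Conditions: mCPBA, TsOH·H2O, MeCN, 55 °C; then 7, rt; aq NaOTf/CH2Cl2 work-up
Reagents that add atoms: sodium trifluoromethanesulfonate [Na+].[O-]S(=O)(=O)C(F)(F)F; p-toluenesulfonic acid Cc1ccc(S(=O)(=O)O)cc1 and mCPBA O=C(OO)c1cccc(Cl)c1 (atoms kept only in intermediates 8 and 9)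
Why: Known one-pot diaryliodonium synthesis, in which the aryl iodide is oxidised to the hydroxy(tosyloxy) derivative of trivalent iodine, this is captured within minutes by the far more nucleophilic trimethoxybenzene (a non-transferable dummy group), and anion metathesis during work-up supplies the weakly coordinating triflate.

Step 5
Reactants: 5 methyl (3S)-3-(2-bromo-4,6-dimethoxyphenyl)-3-(4-methoxyphenyl)propanoate; 10 (3,5-dimethoxyphenyl)(2,4,6-trimethoxyphenyl)iodonium trifluoromethanesulfonate
Product: 12 methyl (2S,3S)-3-(2-bromo-4,6-dimethoxyphenyl)-2-(3,5-dimethoxyphenyl)-3-(4-methoxyphenyl)propanoate, via silyl ketene acetal 11 (not isolated)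
Conditions: LiN(SiMe3)2, Me3SiCl, THF, −78 °C to rt; solvent exchange; 10, Cu(OTf)2 (10 mol%), CH2Cl2, 0 °C to rt
Reagents that add atoms: chlorotrimethylsilane C[Si](C)(C)Cl (atoms kept only in intermediate 11)
Why: Copper-catalysed α-arylation of a silyl ketene acetal with a diaryliodonium salt (known for ester-level enol silanes), in which an aryl complex of trivalent copper hands the unhindered 3,5-dimethoxyphenyl group to the α-carbon under base-free conditions where the product cannot epimerise, and C2 is set as S by 1,3-allylic strain, which holds the C1–H bond in the plane of the ketene acetal so that the electrophile enters anti to the bulky 2-bromo-4,6-dimethoxyphenyl group.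

Step 6
Reactants: 12 methyl (2S,3S)-3-(2-bromo-4,6-dimethoxyphenyl)-2-(3,5-dimethoxyphenyl)-3-(4-methoxyphenyl)propanoate
Product: 14 1-bromo-2-[(1S,2R)-2-(3,5-dimethoxyphenyl)-1-(4-methoxyphenyl)but-3-yn-1-yl]-3,5-dimethoxybenzene, via aldehyde 13 (not isolated)
Conditions: iBu2AlH, CH2Cl2, −78 °C; then MeOH, K2CO3, dimethyl (1-diazo-2-oxopropyl)phosphonate, −78 to 0 °C
Reagents that add atoms: dimethyl (1-diazo-2-oxopropyl)phosphonate CC(=O)C(=[N+]=[N-])P(=O)(OC)OC
Why: Reduction at −78 °C stops at the aluminium hemiacetal and the aldehyde is released only in the presence of the Ohira–Bestmann reagent (Seyferth–Gilbert homologation), so it is trapped as the alkyne as it forms and the epimerisable C2 centre has little lifetime as an α-aryl aldehyde, its spatial arrangement being kept while the descriptor changes to R only through the priority rules.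

Step 7
Reactants: 15 5-iodosalicylaldehyde; 16 4-methoxybenzyl chloride
Product: 17 5-iodo-2-[(4-methoxybenzyl)oxy]benzaldehyde
Conditions: K2CO3, NaI (cat.), DMF, 50 °C
Reagents that add atoms: none
Why: Williamson ether synthesis, in which the phenoxide displaces chloride from the activated benzylic halide and neither the aldehyde nor the aryl iodide reacts.

Step 8
Reactants: 17 5-iodo-2-[(4-methoxybenzyl)oxy]benzaldehyde; 1 1-bromo-3,5-dimethoxybenzene
Product: 19 (3,5-dimethoxyphenyl){5-iodo-2-[(4-methoxybenzyl)oxy]phenyl}methanol (racemic), via Grignard reagent 18 (not isolated)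
Conditions: Mg, THF, 40 °C; then 17, −20 °C; aq NH4Cl
Reagents that add atoms: magnesium [Mg] (kept only in intermediate 18)
Why: Grignard addition to the aldehyde at low temperature is far faster than iodine–magnesium exchange at the electron-rich aryl iodide, and the carbinol centre forms as a racemate, which is irrelevant because it is oxidised in the next step.

Step 9
Reactants: 19 (3,5-dimethoxyphenyl){5-iodo-2-[(4-methoxybenzyl)oxy]phenyl}methanol
Product: 20 (3,5-dimethoxyphenyl){5-iodo-2-[(4-methoxybenzyl)oxy]phenyl}methanone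
Conditions: MnO2, CH2Cl2, rt
Reagents that add atoms: none
Why: Manganese dioxide oxidises the doubly benzylic alcohol chemoselectively to the benzophenone and leaves the benzylic ether and the aryl iodide intact.

Step 10
Reactants: 20 (3,5-dimethoxyphenyl){5-iodo-2-[(4-methoxybenzyl)oxy]phenyl}methanone
Product: 21 [(3,5-dimethoxyphenyl){5-iodo-2-[(4-methoxybenzyl)oxy]phenyl}methylidene]hydrazine (E/Z mixture)
Conditions: N2H4·H2O, AcOH (cat.), EtOH, 80 °C
Reagents that add atoms: hydrazine NN
Why: Acid-catalysed condensation with excess hydrazine gives the N-unsubstituted hydrazone, whose E and Z isomers converge on one diazo compound.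

Step 11
Reactants: 21 [(3,5-dimethoxyphenyl){5-iodo-2-[(4-methoxybenzyl)oxy]phenyl}methylidene]hydrazine
Product: 23 (2S,3R)-3-(3,5-dimethoxyphenyl)-5-iodo-2-(4-methoxyphenyl)-2,3-dihydro-1-benzofuran (cis), via diazo compound 22 (not isolated)
Conditions: MnO2, CH2Cl2, 0 °C, filtration; then Rh2(R-PTAD)4 (1 mol%), CH2Cl2, −20 °C to rt
Reagents that add atoms: none
Why: Dehydrogenation gives the diaryldiazomethane and the chiral dirhodium tetracarboxylate turns it into a donor/donor carbene that inserts into the activated O–CH2 bond five atoms away (known enantioselective intramolecular C–H insertion to 2,3-diaryl-dihydrobenzofurans), the catalyst fixing benzofuran C3 as R and the concerted insertion giving the kinetically preferred cis arrangement at benzofuran C2.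

Step 12
Reactants: 23 (2S,3R)-3-(3,5-dimethoxyphenyl)-5-iodo-2-(4-methoxyphenyl)-2,3-dihydro-1-benzofuran
Product: 24 (2R,3R)-3-(3,5-dimethoxyphenyl)-5-iodo-2-(4-methoxyphenyl)-2,3-dihydro-1-benzofuran (trans)
Conditions: CF3CO2H, CH2Cl2, 0 °C to rt
Reagents that add atoms: none
Why: Acid-mediated epimerisation, in which reversible ionisation of the benzofuran C2–O bond to a 4-methoxybenzylic cation and reclosure deliver the thermodynamically preferred trans isomer, so benzofuran C2 is inverted to R under thermodynamic control while benzofuran C3 is not involved.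

Step 13
Reactants: 14 1-bromo-2-[(1S,2R)-2-(3,5-dimethoxyphenyl)-1-(4-methoxyphenyl)but-3-yn-1-yl]-3,5-dimethoxybenzene; 24 (2R,3R)-3-(3,5-dimethoxyphenyl)-5-iodo-2-(4-methoxyphenyl)-2,3-dihydro-1-benzofuran
Product: 25 (2R,3R)-5-[(3S,4S)-4-(2-bromo-4,6-dimethoxyphenyl)-3-(3,5-dimethoxyphenyl)-4-(4-methoxyphenyl)but-1-yn-1-yl]-3-(3,5-dimethoxyphenyl)-2-(4-methoxyphenyl)-2,3-dihydro-1-benzofuran
Conditions: PdCl2(PPh3)2 (3 mol%), CuI (5 mol%), Et3N, THF, rt, degassed
Reagents that add atoms: none
Why: Sonogashira coupling, in which zerovalent palladium inserts into the aryl iodide at room temperature and leaves the hindered aryl bromide untouched, and triethylamine is too weak a base to disturb the propargylic centre.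

Step 14
Reactants: 25 (2R,3R)-5-[(3S,4S)-4-(2-bromo-4,6-dimethoxyphenyl)-3-(3,5-dimethoxyphenyl)-4-(4-methoxyphenyl)but-1-yn-1-yl]-3-(3,5-dimethoxyphenyl)-2-(4-methoxyphenyl)-2,3-dihydro-1-benzofuran
Product: 26 (2R,3R)-5-{(E)-[(2S,3S)-2-(3,5-dimethoxyphenyl)-4,6-dimethoxy-3-(4-methoxyphenyl)-2,3-dihydro-1H-inden-1-ylidene]methyl}-3-(3,5-dimethoxyphenyl)-2-(4-methoxyphenyl)-2,3-dihydro-1-benzofuran (target octamethyl ether)
Conditions: Pd(PPh3)4 (10 mol%), HCO2Na (2 equiv), DMF/H2O 10:1, 80 °C, degassed
Reagents that add atoms: none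
Why: Zerovalent palladium inserts into the C3a–Br bond, the arylpalladium bromide adds syn across the C3≡C8 triple bond (C3a to C3, palladium to C8), bromide is exchanged for formate, carbon dioxide is lost and the C8–H bond forms by reductive elimination with retention at the vinyl carbon. The closest known reaction type is the reductive (hydroarylative) Heck cyclisation of ortho-haloaryl alkynes to alkylidene indanes with formate as hydride donor. The indane ring (C1, C2, C3, C3a, C7a) closes 5-exo-dig, because the three-atom tether C7a–C1–C2 cannot deliver C3a to the distal carbon C8 in a syn transition state. No stereocentre is created; the alkene geometry (C8–H cis to C3a, dihydrobenzofuranyl cis to C2) is dictated by the syn insertion and the retentive hydride transfer. The step needs cyclisation to outrun hydrodebromination of the arylpalladium species, no E/Z isomerisation of the α-aryl vinylpalladium intermediate and no palladium hydride-mediated shift of the new alkene into the ring; the intramolecular insertion is fast, the vinylpalladium species has no β-hydrogen, and excess formate at moderate temperature captures it quickly. C1, C2 and the two dihydrobenzofuran centres are spectators, since no base strong enough to remove the C2 hydrogen is present.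

Step 15
Reactants: 26 target octamethyl ether
Product: 27 (2S,3S)-1-{(E)-[(2R,3R)-3-(3,5-dihydroxyphenyl)-2-(4-hydroxyphenyl)-2,3-dihydro-1-benzofuran-5-yl]methylidene}-2-(3,5-dihydroxyphenyl)-3-(4-hydroxyphenyl)-2,3-dihydro-1H-indene-4,6-diol (CNP0184753.1)
Conditions: BBr3 (16 equiv), CH2Cl2, −78 to 0 °C; MeOH quench at −78 °C
Reagents that add atoms: none
Why: Boron tribromide ether cleavage, in which each methoxy oxygen is complexed and bromide removes the methyl group, and at low temperature the trans-dihydrobenzofuran (already the stable epimer) and the exocyclic stilbene-type alkene are expected to survive, no stereocentre being involved.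

Compound list
1 | 1-bromo-3,5-dimethoxybenzene | COc1cc(Br)cc(OC)c1 | starting material
2 | 2-bromo-4,6-dimethoxybenzaldehyde | O=Cc1c(Br)cc(OC)cc1OC | intermediate
3 | methyl (2E)-3-(2-bromo-4,6-dimethoxyphenyl)prop-2-enoate | COC(=O)/C=C/c1c(Br)cc(OC)cc1OC | intermediate
4 | 4-methoxyphenylboronic acid | COc1ccc(B(O)O)cc1 | starting material
5 | methyl (3S)-3-(2-bromo-4,6-dimethoxyphenyl)-3-(4-methoxyphenyl)propanoate | COc1ccc([C@@H](c2c(OC)cc(OC)cc2Br)CC(=O)OC)cc1 | intermediate
6 | 1-iodo-3,5-dimethoxybenzene | COc1cc(I)cc(OC)c1 | starting material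
7 | 1,3,5-trimethoxybenzene | COc1cc(OC)cc(OC)c1 | starting material
8 | 1-[hydroxy(tosyloxy)iodo]-3,5-dimethoxybenzene | COc1cc(OC)cc(I(O)OS(=O)(=O)c2ccc(C)cc2)c1 | intermediate
9 | (3,5-dimethoxyphenyl)(2,4,6-trimethoxyphenyl)iodonium 4-methylbenzenesulfonate | COc1cc(OC)cc([I+]c2c(OC)cc(OC)cc2OC)c1.Cc1ccc(S(=O)(=O)[O-])cc1 | intermediate
10 | (3,5-dimethoxyphenyl)(2,4,6-trimethoxyphenyl)iodonium trifluoromethanesulfonate | COc1cc(OC)cc([I+]c2c(OC)cc(OC)cc2OC)c1.[O-]S(=O)(=O)C(F)(F)F | intermediate
11 | {[(3S)-3-(2-bromo-4,6-dimethoxyphenyl)-1-methoxy-3-(4-methoxyphenyl)prop-1-en-1-yl]oxy}trimethylsilane (E/Z mixture) | COc1ccc([C@@H](c2c(OC)cc(OC)cc2Br)C=C(OC)O[Si](C)(C)C)cc1 | intermediate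
12 | methyl (2S,3S)-3-(2-bromo-4,6-dimethoxyphenyl)-2-(3,5-dimethoxyphenyl)-3-(4-methoxyphenyl)propanoate | COc1ccc([C@@H](c2c(OC)cc(OC)cc2Br)[C@H](C(=O)OC)c2cc(OC)cc(OC)c2)cc1 | intermediate
13 | (2S,3S)-3-(2-bromo-4,6-dimethoxyphenyl)-2-(3,5-dimethoxyphenyl)-3-(4-methoxyphenyl)propanal | COc1ccc([C@@H](c2c(OC)cc(OC)cc2Br)[C@H](C=O)c2cc(OC)cc(OC)c2)cc1 | intermediate
14 | 1-bromo-2-[(1S,2R)-2-(3,5-dimethoxyphenyl)-1-(4-methoxyphenyl)but-3-yn-1-yl]-3,5-dimethoxybenzene | COc1ccc([C@@H](c2c(OC)cc(OC)cc2Br)[C@H](C#C)c2cc(OC)cc(OC)c2)cc1 | intermediate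
15 | 5-iodosalicylaldehyde | O=Cc1cc(I)ccc1O | starting material
16 | 4-methoxybenzyl chloride | COc1ccc(CCl)cc1 | starting material
17 | 5-iodo-2-[(4-methoxybenzyl)oxy]benzaldehyde | COc1ccc(COc2ccc(I)cc2C=O)cc1 | intermediate
18 | (3,5-dimethoxyphenyl)magnesium bromide | COc1cc(OC)cc([Mg]Br)c1 | intermediate
19 | (3,5-dimethoxyphenyl){5-iodo-2-[(4-methoxybenzyl)oxy]phenyl}methanol (racemic) | COc1ccc(COc2ccc(I)cc2C(O)c2cc(OC)cc(OC)c2)cc1 | intermediate
20 | (3,5-dimethoxyphenyl){5-iodo-2-[(4-methoxybenzyl)oxy]phenyl}methanone | COc1ccc(COc2ccc(I)cc2C(=O)c2cc(OC)cc(OC)c2)cc1 | intermediate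
21 | [(3,5-dimethoxyphenyl){5-iodo-2-[(4-methoxybenzyl)oxy]phenyl}methylidene]hydrazine | COc1ccc(COc2ccc(I)cc2C(=NN)c2cc(OC)cc(OC)c2)cc1 | intermediate
22 | 2-[diazo(3,5-dimethoxyphenyl)methyl]-4-iodo-1-[(4-methoxybenzyl)oxy]benzene | COc1ccc(COc2ccc(I)cc2C(=[N+]=[N-])c2cc(OC)cc(OC)c2)cc1 | intermediate
23 | (2S,3R)-3-(3,5-dimethoxyphenyl)-5-iodo-2-(4-methoxyphenyl)-2,3-dihydro-1-benzofuran (cis) | Ic1ccc2c(c1)[C@@H](c1cc(OC)cc(OC)c1)[C@@H](c1ccc(OC)cc1)O2 | intermediate
24 | (2R,3R)-3-(3,5-dimethoxyphenyl)-5-iodo-2-(4-methoxyphenyl)-2,3-dihydro-1-benzofuran (trans) | Ic1ccc2c(c1)[C@@H](c1cc(OC)cc(OC)c1)[C@H](c1ccc(OC)cc1)O2 | intermediate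
25 | (2R,3R)-5-[(3S,4S)-4-(2-bromo-4,6-dimethoxyphenyl)-3-(3,5-dimethoxyphenyl)-4-(4-methoxyphenyl)but-1-yn-1-yl]-3-(3,5-dimethoxyphenyl)-2-(4-methoxyphenyl)-2,3-dihydro-1-benzofuran | COc1ccc([C@@H](c2c(OC)cc(OC)cc2Br)[C@H](C#Cc2ccc3c(c2)[C@@H](c2cc(OC)cc(OC)c2)[C@H](c2ccc(OC)cc2)O3)c2cc(OC)cc(OC)c2)cc1 | intermediate
26 | (2R,3R)-5-{(E)-[(2S,3S)-2-(3,5-dimethoxyphenyl)-4,6-dimethoxy-3-(4-methoxyphenyl)-2,3-dihydro-1H-inden-1-ylidene]methyl}-3-(3,5-dimethoxyphenyl)-2-(4-methoxyphenyl)-2,3-dihydro-1-benzofuran | COc1ccc([C@H]2c3c(OC)cc(OC)cc3/C(=C/c3ccc4c(c3)[C@@H](c3cc(OC)cc(OC)c3)[C@H](c3ccc(OC)cc3)O4)[C@@H]2c2cc(OC)cc(OC)c2)cc1 | intermediate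
27 | (2S,3S)-1-{(E)-[(2R,3R)-3-(3,5-dihydroxyphenyl)-2-(4-hydroxyphenyl)-2,3-dihydro-1-benzofuran-5-yl]methylidene}-2-(3,5-dihydroxyphenyl)-3-(4-hydroxyphenyl)-2,3-dihydro-1H-indene-4,6-diol | Oc1ccc([C@H]2c3c(O)cc(O)cc3/C(=C/c3ccc4c(c3)[C@@H](c3cc(O)cc(O)c3)[C@H](c3ccc(O)cc3)O4)[C@@H]2c2cc(O)cc(O)c2)cc1 | target

Total step count: 15.
Longest linear sequence: 9 steps (steps 7 to 15, from 5-iodosalicylaldehyde 15); the alkyne branch is 8 steps (steps 1, 2, 3, 5, 6, 13, 14, 15) and step 4 is a one-step side branch.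

Steps most likely to fail

Step 5. The crowded ketene acetal may be arylated slowly, or the 1,3-allylic strain bias may give incomplete facial selectivity at C2. The fallback puts C2 under catalyst control and sets out from ester 5. Saponification (LiOH, THF/H2O) should give (3S)-3-(2-bromo-4,6-dimethoxyphenyl)-3-(4-methoxyphenyl)propanoic acid F1. Activation as the mixed pivalic anhydride (t-BuCOCl, Et3N) and acylation of 1,3-oxazolidin-2-one (LiCl) should give the N-acyl oxazolidinone F2. Silylation (NaN(SiMe3)2, Me3SiCl, THF, −78 °C) gives the Z silyl ketene N,O-acetal F3. This is arylated with iodonium salt 10 under Cu(OTf)2 and a chiral bis(oxazoline) ligand, a known enantioselective α-arylation of N-acyl oxazolidinones in which the ligand chooses the face; the ligand antipode is matched to the substrate bias to give the (2S,3S)-α-aryl imide F4. Transesterification with MeOMgBr (MeMgBr, MeOH, CH2Cl2, 0 °C) comes back to the route at ester 12.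

Step 6. The transient α-aryl aldehyde may enolise in basic methanol before it is homologated, which would erode the configuration at C2. The fallback avoids any base while C2 is next to a carbonyl group and sets out from ester 12. Reduction with iBu2AlH at −78 °C and a neutral tartrate work-up gives aldehyde 13, which is used at once. Dibromo-olefination (CBr4, PPh3, 2,6-lutidine, CH2Cl2, 0 °C, the first half of the Corey–Fuchs sequence) should give the 1,1-dibromoalkene F5. Palladium-catalysed hydrogenolysis of the bromine trans to the chain (Bu3SnH, Pd(PPh3)4, toluene, rt) gives the (Z)-bromoalkene F6. Anti elimination with Bu4NF·3H2O in DMF at 60 °C comes back to the route at alkyne 14; the aryl bromide is not touched because no organolithium reagent is used.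

Step 14. The α-aryl vinylpalladium intermediate may isomerise before hydride capture (loss of alkene geometry), the aryl bromide may be reduced before it cyclises, or a palladium hydride may move the alkene into the ring. The fallback forms the same C3–C3a bond by alkene insertion and β-hydride elimination and sets out from alkyne 14. Hydroboration with pinacolborane (Cp2Zr(H)Cl cat., CH2Cl2, rt) should give the (E)-alkenylboronate F7. Suzuki–Miyaura coupling with iodide 24 (Pd(PPh3)4, aq K2CO3, THF, 40 °C) gives the (E)-alkene F8 with the aryl bromide intact. An intramolecular Mizoroki–Heck reaction (Pd(OAc)2, P(o-tol)3, Ag2CO3, MeCN, 80 °C) then closes the ring 5-exo-trig. Syn insertion puts palladium on C8, the only β-hydrogen is the one on C3, and syn elimination after one bond rotation should convert the E alkene stereospecifically into the exocyclic alkene with C8–H cis to C3a. This comes back to the route at octamethyl ether 26.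

Further compounds
F1 | step 5 | (3S)-3-(2-bromo-4,6-dimethoxyphenyl)-3-(4-methoxyphenyl)propanoic acid | COc1ccc([C@@H](c2c(OC)cc(OC)cc2Br)CC(=O)O)cc1
F2 | step 5 | 3-[(3S)-3-(2-bromo-4,6-dimethoxyphenyl)-3-(4-methoxyphenyl)propanoyl]-1,3-oxazolidin-2-one | COc1ccc([C@@H](c2c(OC)cc(OC)cc2Br)CC(=O)N2CCOC2=O)cc1
F3 | step 5 | 3-[(1Z,3S)-3-(2-bromo-4,6-dimethoxyphenyl)-3-(4-methoxyphenyl)-1-(trimethylsilyloxy)prop-1-en-1-yl]-1,3-oxazolidin-2-one | COc1ccc([C@@H](c2c(OC)cc(OC)cc2Br)/C=C(\O[Si](C)(C)C)N2CCOC2=O)cc1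
F4 | step 5 | 3-[(2S,3S)-3-(2-bromo-4,6-dimethoxyphenyl)-2-(3,5-dimethoxyphenyl)-3-(4-methoxyphenyl)propanoyl]-1,3-oxazolidin-2-one | COc1ccc([C@@H](c2c(OC)cc(OC)cc2Br)[C@H](C(=O)N2CCOC2=O)c2cc(OC)cc(OC)c2)cc1
F5 | step 6 | 1-bromo-2-[(1S,2R)-4,4-dibromo-2-(3,5-dimethoxyphenyl)-1-(4-methoxyphenyl)but-3-en-1-yl]-3,5-dimethoxybenzene | COc1ccc([C@@H](c2c(OC)cc(OC)cc2Br)[C@H](C=C(Br)Br)c2cc(OC)cc(OC)c2)cc1
F6 | step 6 | 1-bromo-2-[(1S,2R,3Z)-4-bromo-2-(3,5-dimethoxyphenyl)-1-(4-methoxyphenyl)but-3-en-1-yl]-3,5-dimethoxybenzene | COc1ccc([C@@H](c2c(OC)cc(OC)cc2Br)[C@H](/C=C\Br)c2cc(OC)cc(OC)c2)cc1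
F7 | step 14 | 2-[(1E,3S,4S)-4-(2-bromo-4,6-dimethoxyphenyl)-3-(3,5-dimethoxyphenyl)-4-(4-methoxyphenyl)but-1-en-1-yl]-4,4,5,5-tetramethyl-1,3,2-dioxaborolane | COc1ccc([C@@H](c2c(OC)cc(OC)cc2Br)[C@H](/C=C/B2OC(C)(C)C(C)(C)O2)c2cc(OC)cc(OC)c2)cc1
F8 | step 14 | (2R,3R)-5-[(1E,3S,4S)-4-(2-bromo-4,6-dimethoxyphenyl)-3-(3,5-dimethoxyphenyl)-4-(4-methoxyphenyl)but-1-en-1-yl]-3-(3,5-dimethoxyphenyl)-2-(4-methoxyphenyl)-2,3-dihydro-1-benzofuran | COc1ccc([C@@H](c2c(OC)cc(OC)cc2Br)[C@H](/C=C/c2ccc3c(c2)[C@@H](c2cc(OC)cc(OC)c2)[C@H](c2ccc(OC)cc2)O3)c2cc(OC)cc(OC)c2)cc1
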